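All constants were set for the occasion; the result is computed.

Answer 4 questions on this flask.

substrate 0.35 M; salt in the second phase 0.630 M; spent carrier 7.0 mM; time 80 s; volume of the second phase over the first 2.0

    spent carrier + salt in the second phase ⇌ fresh carrier + spent salt in the second phase (K1 = 0.212, k1 = 6.13 M⁻¹ s⁻¹)
    substrate + fresh carrier → target + spent carrier (k2 = 52.3 M⁻¹ s⁻¹)
    target + fresh carrier → over-reaction product + fresh carrier (k3 = 69.5 M⁻¹ s⁻¹)
    crystals ⇌ target, rate k4*(cs4 - [target]) while solid is left; crystals form when [target] > cs4 (cs4 = 4.7 mM, k4 = 9.62 s⁻¹)
    substrate + spent carrier ⇌ idle complex, settled at all times (K5 = 55 M⁻¹)

- amounts and yields of target count crystals too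
- in the second phase: salt in the second phase, spent salt in the second phase; everything else is in the first
- charges count per volume of the first phase; a concentration in a rate is the amount of a species over the volume of its own phase; every rate counts per litre of the first phase
- given per volume of solution although it is solid: crystals
- run time (flask): 80 s

- the target and crystals together standing at 80 s, as a percentage of the substrate charged
- concentration of target in solution at 40 s, in percent of saturation
- the change that raises the amount of target and crystals together at 80 s, in percent of the substrate charged most ("none" if none brings more than 2 percentage points) (north-east / south / north / none)
- amount of target and crystals together at 80 s, in percent of the substrate charged, after south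

- north-east: doubling the amount of salt in the second phase, all else as stated
- south: doubling the dissolution coefficient of step 4, all else as stated
- north: doubling the solubility in step 4, all else as stated

1. Turn the question round. Each target costs one salt, and the salt charge of 0.630 M exceeds the substrate charge of 0.35 M, so substrate is the limiting reagent. To use up the substrate in 80 s, the flask must make target at 4.37 mM s⁻¹ on average. Test the carrier against that rate.

2. Count the free carrier. Idle complex stands at balance, and K5 times the starting substrate is 19. So of 7.0 mM charged, about 0.346 mM stays free as spent carrier.

3. Compare the two halves of the round. Salt in its own phase is 0.315 M, so spent carrier turns over at 1.93 s⁻¹. Substrate turns fresh carrier over at 18.3 s⁻¹. Step 1 is therefore the rate-limiting step: the turnover of fresh carrier is faster than that of spent carrier by a factor of 9.48.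

4. Take the regeneration rate, the forward rate of step 1 on free spent carrier and salt in its own phase: 0.667 mM s⁻¹. That falls short of the needed rate by a factor of 6.55. Expect 15.3%.

5. Let crystals carry away target as fast as the regeneration rate makes it. Dissolved target then stands above solubility by the regeneration rate over k4, which gives 101%.

6. Look for k4 and solubility in the regeneration rate: neither appears. So south gives 15.3%, and the best change is north-east.

7. Read the forecast: 15.4%, 101.5%, north-east, and 15.4% after south. Its yield lies a little above mine. Its ground for the choice: “doubling the salt nearly doubles the rate”.

8. Read the flask: 15.3%, 101%, north-east with a gain of 17 percentage points, and 15.3% after south.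

9. Compare the two half-lives. At 40.2 s the half-life of spent carrier by the forward step 1 is 0.38 s, longer than the 0.042 s of fresh carrier by step 2. At 40.0 s this flask holds 0.590% of its catalyst as fresh carrier, 5.40% as spent carrier and 94.0% as idle complex. For the forecast's yield to part from the flask, the computed yield moves by 5 points at a salt charge of 0.430 M below or 0.824 M above the present one.

10. Use the regeneration rate on the neighbour flask with 0.028 M of spent carrier: it becomes 2.67 mM s⁻¹, which gives 61.0% at 80.0 s. That neighbour computes to 66.7%, above the reckoning, with 24% of its substrate left.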